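## The problem

The target, 3,5-dibromo-2-(2,4-dibromophenoxy)-4-methoxyphenol (20), is two benzene rings joined through one ether oxygen (C2–O–C1'). It has no stereocentre, so every selectivity question is one of regiochemistry. Ring A is pentasubstituted in a fixed order (C1 OH, C2 aryloxy, C3 Br, C4 OMe, C5 Br), with C6 the only C–H. Ring B carries bromine at C2' and C4'.

Four aryl bromides make a conventional metal-mediated or SNAr ether coupling awkward, because the reacting halide must be told apart from the spectators. Once the bromines are in place, organolithium reagents, zerovalent metals and hydrogenolysis are all excluded.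

Ring A has two further hazards. A free C1 hydroxyl directs electrophiles to C6, the one position that must stay unsubstituted. The C1-OH/C4-OMe pair is also a hydroquinone monoether that electrophilic halogen can oxidise to a quinone. The C1 oxygen must therefore be an electron-poor ester while ring A is brominated.

Ring B is deactivated and cannot be brominated cleanly on the assembled ether, so its bromines must arrive with it. The feature that allows this is that C2'–C5' of ring B carry Br, H, Br, H, the same sequence as C3–C6 of 3,5-dibromo-2H-pyran-2-one (13). What remains of ring B, C1'(O)–C6'(H), is then an ethynyl ether of the ring A phenol, ynol ether 10.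

## Retrosynthesis

**Ring A bromines (20 ⇐ 19 ⇐ 17).** The C3–Br and C5–Br bonds are cut first, with the C1 oxygen as an acetate. Carrying these bromines from the start is ruled out because the alkynyl ether is made with an alkyllithium. Brominating free phenol 16 is ruled out because the hydroxyl sends bromine to C6 and invites quinone formation. In acetate 17 the only strong donors are the C4 methoxy and the C2 aryloxy group. They reinforce each other at C5 (ortho/para) and C3 (ortho/ortho), while C6 is meta to both and ortho only to the weak acetoxy donor. The forward reaction must stop after two substitutions and reach the flanked C3 position without touching ring B. Methanolysis of 19 then frees 20.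

**Protecting-group exchange (17 ⇐ 16 ⇐ 15).** Upstream the C1 oxygen must survive carbonate base, an alkyllithium and heating, which an acetal does and an ester does not. A methoxymethyl ether is, however, an activating ortho/para director and would reopen C6. It is therefore exchanged for acetate after the ring-forming step, at a cost of two simple steps.

**Ring B by cycloaddition (15 ⇐ 10 + 13, through 14).** The C1'–C2' and C5'–C6' bonds are cut, so ring B is the sum of the four carbons C3–C6 of pyrone 13 and the two alkyne carbons of 10. The neighbouring cut, C1'–O by coupling a ring A phenol with a 2,4-dibromophenyl electrophile, needs a specially differentiated aryl donor and is kept only as a reserve. The cycloaddition delivers both ring B bromines in their final positions and needs no metal. The forward step must join the terminal alkyne carbon to pyrone C6 and the oxygen-bearing carbon to C3; bridged lactone 14 then aromatises by decarboxylation. The precursors are a one-step pyrone and a four-step alkynyl ether.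

**Alkynyl ether (10 ⇐ 7 ⇐ 4 + 5).** The O–C(sp) bond is traced to dichlorovinyl ether 7, made from phenol 4 and trichloroethylene 5 through dichloroacetylene 6. Double dehydrochlorination and metal–halogen exchange, through 8 and 9, give 10 after protonation. This route needs only the phenol and an inexpensive C2 reagent. It demands that ring A carry no halogen yet, which the late bromination already ensures.

**Ring A oxygenation pattern (4 ⇐ 2 ⇐ 1).** The C2 oxygen of ring A is traced to the formyl group of 2-hydroxy-5-methoxybenzaldehyde 1 by oxygen insertion (Baeyer–Villiger, via formate 3). In 1 the formyl group is ortho to the hydroxyl and meta to the methoxy group, exactly the relation of the C2 oxygen to C1 and C4. Mono-protection of a catechol, which would require distinguishing two similar hydroxyls, is thereby avoided; the existing hydroxyl of 1 is simply masked first as ether 2.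

**Pyrone (13 ⇐ 11).** Both C–Br bonds of 13 are cut back to coumalic acid 11. Its carboxyl group marks C5 for ipso-bromodecarboxylation (giving 12), and C3 is the remaining nucleophilic position of the pyrone.

## Roads not taken

**Alternative 1: xanthone oxygen insertion and carbonyl excision.**
- Cut: the ring A C1–O bond, plus the carbon that stands where the C2' bromine must be. The target is traced to lactone A1 (2,6,8-tribromo-7-methoxy-11H-dibenzo[b,e][1,4]dioxepin-11-one) and then to xanthone A2 (2,4,7-tribromo-3-methoxy-9H-xanthen-9-one).
- Forward key step: a peracid Baeyer–Villiger oxidation of A2 with migration of the ring A carbon gives A1. Hydrolysis frees the C1 phenol and leaves acid A3 (5-bromo-2-(2,4-dibromo-6-hydroxy-3-methoxyphenoxy)benzoic acid), whose carboxyl group must then be replaced by bromine.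
- Merits: the diaryl ether and the ring A oxygen pattern are fixed inside a rigid tricycle built by classical acylation chemistry. No labile alkynyl ether is handled.
- Weak points:
  - The xanthone carbonyl is a doubly aryl-conjugated, vinylogous carbonate-like ketone and is a poor Baeyer–Villiger substrate.
  - The required migrating carbon has a para methoxy group that is twisted out of conjugation by two flanking bromines, and two meta bromines, so the ring B carbon may migrate instead.
  - Bromodecarboxylation of an unactivated benzoic acid such as A3 is unreliable.
  - A2 itself needs three regiodefined bromines.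
- Comparison: this road has two weakly precedented operations against one in the chosen plan, and it is longer. Its advantage is the robust intermediates. The chosen plan offsets that with a short and conventional preparation of both cycloaddition partners.

**Alternative 2: formal [3+3] cyclocondensation building ring A as a salicylate.**
- Cut: the C2–C3 and C5–C6 bonds of ring A. Ring B comes from 2,4-dibromophenol A8, which is O-alkylated to β-keto ester A5 (methyl 4-(2,4-dibromophenoxy)-3-oxobutanoate) and converted to bis-silyl dienol ether A6.
- Forward key step: Lewis acid-mediated condensation of A6 with the symmetrical C3 bis-acetal A7 (1,1,2,3,3-pentamethoxypropane) gives salicylate A4 (methyl 3-(2,4-dibromophenoxy)-2-hydroxy-5-methoxybenzoate). Dibromination ortho to methoxy, saponification and protodecarboxylation follow.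
- Merits:
  - Ring B is bought with its bromines, and no diaryl ether coupling is needed.
  - The C3 partner is symmetrical, so the cyclisation has no regiochemical issue.
  - The ester occupies the future C6 position, so the free phenol can be brominated without a protecting-group exchange.
  - On paper it is about seven steps, two or three fewer than the chosen plan, and its control of the ring A bromination is more elegant.
- Weak points:
  - Cyclisations of 4-aryloxy dienes of this kind with inductively deactivated alkoxy-malonaldehyde acetals are typically modest.
  - The route ends with decarboxylation of a tetrabrominated salicylic acid, which requires heat or acid on the finished, oxidation-prone hydroquinone monoether.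
- Comparison: in step count and bromination control this road is as good or better. The chosen plan sets against it a ring-forming step under neutral thermal conditions, partners made by routine high-yielding reactions, and a mild final deprotection in place of a forcing last step.

**Alternative 3: ring A from a methoxydibromopyrone and an aryloxyalkynyl boronate.**
- Cut: the C2–C3 and C1–C6 bonds of ring A.
- Forward key step: [4+2] cycloaddition of pyrone A10 (3,5-dibromo-4-methoxy-2H-pyran-2-one) with alkynyl boronate A11 (2-[(2,4-dibromophenoxy)ethynyl]-4,4,5,5-tetramethyl-1,3,2-dioxaborolane) and decarboxylative aromatisation gives aryl boronate A9 (2-[3,5-dibromo-2-(2,4-dibromophenoxy)-4-methoxyphenyl]-4,4,5,5-tetramethyl-1,3,2-dioxaborolane). Oxidation of the C–B bond then gives the phenol.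
- Merits: this is the most convergent road. All four bromines are carried in by the building blocks, there is no electrophilic bromination and no protecting group, and the endgame is a single oxidation.
- Weak points:
  - The 4-methoxy group makes A10 a vinylogous carbonate and a much poorer electron-poor diene.
  - The boron substituent lowers the nucleophilicity of the alkyne in A11, so the two partners are electronically mismatched and the ring formed is hexasubstituted.
  - A11 cannot be made by the alkyllithium route to alkynyl ethers, because the aryl bromides would exchange.
  - A10 is not a one-step compound.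
- Comparison: if both partners were available and reactive, this road would be shorter than the chosen plan. The chosen plan uses the same cycloaddition logic on ring B instead, where the diene is unencumbered and strongly electron-poor and the alkyne is unencumbered and electron-rich, and where the alkynyl ether is made before any bromine is present.

Key step: step 6

Remark on the chemistry: locants C1–C6 refer to ring A of the target as a phenol and C1'–C6' to ring B. The target has no stereocentre. The E geometry of 7 and the bridgehead centres of transient, racemic 14 are erased later in the route.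

## Route

Step 1
Reactants: 1 2-hydroxy-5-methoxybenzaldehyde
Product: 2 5-methoxy-2-(methoxymethoxy)benzaldehyde
Conditions: MOMCl, i-Pr2NEt, CH2Cl2, 0 °C → rt
Reagents that add atoms: chloromethyl methyl ether, COCCl
Why: Williamson-type O-alkylation of the phenol with an α-chloro ether; the acetal formed withstands the base, alkyllithium and heat of steps 3–6 and cannot migrate to a neighbouring oxygen.

Step 2
Reactants: 2 5-methoxy-2-(methoxymethoxy)benzaldehyde
Product: 4 5-methoxy-2-(methoxymethoxy)phenol, via aryl formate 3 (not isolated)
Conditions: mCPBA, CH2Cl2, 0 °C → rt; aq NaHCO3 wash; then K2CO3 (0.2 equiv), MeOH, rt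
Reagents that add atoms: 3-chloroperoxybenzoic acid, OOC(=O)c1cccc(Cl)c1
Why: Baeyer–Villiger (Dakin-type) oxidation; the ortho-alkoxy aryl group migrates in preference to hydride, and the labile aryl formate is cleaved by mild methanolysis, placing the new hydroxyl ortho to the MOM ether and meta to methoxy.

Step 3
Reactants: 4 5-methoxy-2-(methoxymethoxy)phenol; 5 trichloroethylene
Product: 7 2-{[(E)-1,2-dichloroethenyl]oxy}-4-methoxy-1-(methoxymethoxy)benzene, via dichloroacetylene 6 (not isolated)
Conditions: K2CO3, DMF, 70 °C
Reagents that add atoms: none
Why: Base-mediated elimination–addition, a known preparation of aryl 1,2-dichlorovinyl ethers; the phenoxide adds anti across dichloroacetylene generated and consumed in solution, which fixes the E geometry.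

Step 4
Reactants: 7 2-{[(E)-1,2-dichloroethenyl]oxy}-4-methoxy-1-(methoxymethoxy)benzene
Product: 10 2-(ethynyloxy)-4-methoxy-1-(methoxymethoxy)benzene, via chloroethynyl ether 8 (not isolated), via lithium acetylide 9 (not isolated)
Conditions: n-BuLi (2.2 equiv), THF, –78 → –40 °C; MeOH, –78 °C; used promptly
Reagents that add atoms: none
Why: Known dichlorovinyl ether to ynol ether conversion: vinylic deprotonation and loss of LiCl give the chloroalkyne, lithium–chlorine exchange gives the acetylide, and low-temperature protonation gives the terminal alkynyl ether; ring A carries no halogen, and ortho-lithiation is slow at this temperature with controlled stoichiometry.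

Step 5
Reactants: 11 coumalic acid
Product: 13 3,5-dibromo-2H-pyran-2-one, via 5-bromo-2H-pyran-2-one 12 (not isolated)
Conditions: NBS (2.5 equiv), LiOAc, MeCN/H2O, rt
Reagents that add atoms: N-bromosuccinimide, O=C1CCC(=O)N1Br
Why: Known bromodecarboxylation of a pyrone carboxylate: ipso attack of electrophilic bromine at C5 with loss of CO2, and electrophilic bromination at C3, the other nucleophilic position of the dienol ether system.

Step 6
Reactants: 10 2-(ethynyloxy)-4-methoxy-1-(methoxymethoxy)benzene; 13 3,5-dibromo-2H-pyran-2-one
Product: 15 1-(2,4-dibromophenoxy)-5-methoxy-2-(methoxymethoxy)benzene, via bridged lactone 14 (not isolated)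
Conditions: 13 (2 equiv), PhMe, 90 °C, sealed tube
Reagents that add atoms: none
Why: Proposed new method: the closest known reactions are the thermal inverse-electron-demand Diels–Alder additions of 3,5-dibromo-2-pyrone to enol ethers and the pyrone–alkyne cycloaddition/decarboxylation route to benzenes (ynamine and siloxyalkyne partners included); an aryl ynol ether is the untested 2π partner. The HOMO of 10 is largest at the terminal carbon through oxygen lone-pair donation, and the LUMO of 13 is largest at C6, so an asynchronous concerted [4+2] addition should join the terminal carbon to C6 and the oxygen-bearing carbon to C3. Ring B is thus closed by cycloaddition, giving the 2-oxabicyclo[2.2.2]octadienone 14, which should aromatise at the reaction temperature by retro-[4+2] loss of CO2. The two bridgehead stereocentres of 14 form as a racemate and are destroyed on CO2 loss, so no stereocontrol is needed. The one selectivity required is regiochemical (2,4- and not 3,5-dibromophenoxy); it rests on the matched polarisation of the partners, the orientation that enol ethers show with this pyrone. The aryloxy group has no β-hydrogen, so 10 cannot collapse to a ketene by retro-ene reaction on heating, and the excess of 13 is meant to let cycloaddition outrun oligomerisation of 10. The MOM acetal, the methyl ether and both C–Br bonds are inert under neutral thermal conditions.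

Step 7
Reactants: 15 1-(2,4-dibromophenoxy)-5-methoxy-2-(methoxymethoxy)benzene
Product: 16 2-(2,4-dibromophenoxy)-4-methoxyphenol
Conditions: conc. HCl (cat.), MeOH, 50 °C
Reagents that add atoms: none
Why: Acid-catalysed acetal exchange removes the MOM group as dimethoxymethane; the diaryl ether, methyl ether and aryl bromides are stable to dilute acid.

Step 8
Reactants: 16 2-(2,4-dibromophenoxy)-4-methoxyphenol
Product: 17 2-(2,4-dibromophenoxy)-4-methoxyphenyl acetate
Conditions: Ac2O, pyridine, DMAP (cat.), CH2Cl2, rt
Reagents that add atoms: acetic anhydride, CC(=O)OC(C)=O
Why: DMAP-catalysed O-acylation; the acetate turns the strongest donor of ring A into a weak one and protects the hydroquinone monoether from oxidation during bromination.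

Step 9
Reactants: 17 2-(2,4-dibromophenoxy)-4-methoxyphenyl acetate
Product: 19 3,5-dibromo-2-(2,4-dibromophenoxy)-4-methoxyphenyl acetate, via C5 monobromide 18 (not isolated)
Conditions: Br2 (2.2 equiv), NaOAc, AcOH, rt → 45 °C
Reagents that add atoms: bromine, BrBr
Why: Electrophilic aromatic bromination: the methoxy and aryloxy groups jointly activate C5 (ortho/para, first) and then C3 (ortho/ortho), whereas C6 is meta to both and next to the weakly donating acetoxy group; ring B is deactivated by its two bromines, and NaOAc buffers the HBr formed.

Step 10
Reactants: 19 3,5-dibromo-2-(2,4-dibromophenoxy)-4-methoxyphenyl acetate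
Product: 20 3,5-dibromo-2-(2,4-dibromophenoxy)-4-methoxyphenol
Conditions: HCl (1.25 M in MeOH, cat.), MeOH, rt → 40 °C
Reagents that add atoms: none
Why: Acid-catalysed transesterification of an electron-poor aryl acetate; the non-basic, non-oxidising medium spares the aryl bromides, both ethers and the oxidation-prone phenol.

## Compound list

1 | 2-hydroxy-5-methoxybenzaldehyde | COc1ccc(O)c(C=O)c1 | starting material
2 | 5-methoxy-2-(methoxymethoxy)benzaldehyde | COCOc1ccc(OC)cc1C=O | intermediate
3 | 5-methoxy-2-(methoxymethoxy)phenyl formate | COCOc1ccc(OC)cc1OC=O | intermediate (not isolated)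
4 | 5-methoxy-2-(methoxymethoxy)phenol | COCOc1ccc(OC)cc1O | intermediate
5 | trichloroethylene | ClC=C(Cl)Cl | starting material
6 | dichloroacetylene | ClC#CCl | intermediate (not isolated)
7 | 2-{[(E)-1,2-dichloroethenyl]oxy}-4-methoxy-1-(methoxymethoxy)benzene | Cl/C=C(/Cl)Oc1cc(OC)ccc1OCOC | intermediate
8 | 2-[(chloroethynyl)oxy]-4-methoxy-1-(methoxymethoxy)benzene | ClC#COc1cc(OC)ccc1OCOC | intermediate (not isolated)
9 | {[5-methoxy-2-(methoxymethoxy)phenoxy]ethynyl}lithium | [Li]C#COc1cc(OC)ccc1OCOC | intermediate (not isolated)
10 | 2-(ethynyloxy)-4-methoxy-1-(methoxymethoxy)benzene | C#COc1cc(OC)ccc1OCOC | intermediate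
11 | coumalic acid (2-oxo-2H-pyran-5-carboxylic acid) | O=C(O)c1ccc(=O)oc1 | starting material
12 | 5-bromo-2H-pyran-2-one | O=c1ccc(Br)co1 | intermediate (not isolated)
13 | 3,5-dibromo-2H-pyran-2-one | O=c1occ(Br)cc1Br | intermediate
14 | 4,7-dibromo-5-[5-methoxy-2-(methoxymethoxy)phenoxy]-2-oxabicyclo[2.2.2]octa-5,7-dien-3-one (racemic) | O=C1OC2C=C(Oc3cc(OC)ccc3OCOC)C1(Br)C=C2Br | intermediate (not isolated)
15 | 1-(2,4-dibromophenoxy)-5-methoxy-2-(methoxymethoxy)benzene | COCOc1ccc(OC)cc1Oc1ccc(Br)cc1Br | intermediate
16 | 2-(2,4-dibromophenoxy)-4-methoxyphenol | COc1ccc(O)c(Oc2ccc(Br)cc2Br)c1 | intermediate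
17 | 2-(2,4-dibromophenoxy)-4-methoxyphenyl acetate | COc1ccc(OC(C)=O)c(Oc2ccc(Br)cc2Br)c1 | intermediate
18 | 5-bromo-2-(2,4-dibromophenoxy)-4-methoxyphenyl acetate | COc1cc(Oc2ccc(Br)cc2Br)c(OC(C)=O)cc1Br | intermediate (not isolated)
19 | 3,5-dibromo-2-(2,4-dibromophenoxy)-4-methoxyphenyl acetate | COc1c(Br)cc(OC(C)=O)c(Oc2ccc(Br)cc2Br)c1Br | intermediate
20 | 3,5-dibromo-2-(2,4-dibromophenoxy)-4-methoxyphenol | COc1c(Br)cc(O)c(Oc2ccc(Br)cc2Br)c1Br | target

## Step count and risks

Total steps: 10. Longest linear sequence: 9 (steps 1–4 and 6–10); step 5 is a one-step branch.

**Step 6 (key step, proposed new method).**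
- Risk: oligomerisation or hydration of the alkynyl ether may outpace cycloaddition. Addition with the reverse orientation is also possible, because an aryloxy group polarises the alkyne less strongly than an alkoxy or amino group.
- Fallback (known chemistry; sets out from 4, returns at 15): phenol 4 is O-arylated with bis(2,4-dibromophenyl)iodonium chloride F1 in aqueous NaOH/dioxane at 80 °C. F1 is prepared from 1,3-dibromobenzene with iodyl sulfate, (IO)2SO4, in H2SO4 followed by chloride precipitation. This ligand coupling on trivalent iodine is the established entry to polybrominated diphenyl ethers. It uses no transition metal, so the aryl bromides are untouched, and the MOM ether is stable to the base. It replaces steps 3–6 but gives up the cycloaddition.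

**Step 4.**
- Risk: decomposition of the terminal aryl alkynyl ether (oligomerisation, or hydration to the aryl acetate) during concentration or chromatography.
- Fallback (sets out from 9, returns at 10): acetylide 9 is quenched with i-Pr3SiOTf instead of MeOH to give the storable silyl-capped ynol ether, {[5-methoxy-2-(methoxymethoxy)phenoxy]ethynyl}tri(propan-2-yl)silane F2. It is purified and then desilylated with Bu4NF in THF at 0 °C immediately before step 6, so that 10 is carried forward as a solution without concentration.

**Step 9.**
- Risk: the second bromination at the flanked C3 position may stall, and forcing it may bring substitution at C6 or at C6' of ring B, or partial loss of the acetate followed by oxidation of the hydroquinone monoether.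
- Fallback (sets out from 16, returns at 20): phenol 16 is converted with MsCl/Et3N into 2-(2,4-dibromophenoxy)-4-methoxyphenyl methanesulfonate F3. The sulfonate is a stronger deactivator than acetate and is stable to HBr and to more forcing bromination. Bromination with Br2/NaOAc/AcOH passes through the C5 monobromide, 5-bromo-2-(2,4-dibromophenoxy)-4-methoxyphenyl methanesulfonate F4, to 3,5-dibromo-2-(2,4-dibromophenoxy)-4-methoxyphenyl methanesulfonate F5. The mesylate is then cleaved with NaOH in MeOH/H2O at 60 °C and the mixture acidified to give 20.

## Further compounds

F1 | step 6 | bis(2,4-dibromophenyl)iodonium chloride | Brc1ccc([I+]c2ccc(Br)cc2Br)c(Br)c1.[Cl-]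
F2 | step 4 | {[5-methoxy-2-(methoxymethoxy)phenoxy]ethynyl}tri(propan-2-yl)silane | COCOc1ccc(OC)cc1OC#C[Si](C(C)C)(C(C)C)C(C)C
F3 | step 9 | 2-(2,4-dibromophenoxy)-4-methoxyphenyl methanesulfonate | COc1ccc(OS(C)(=O)=O)c(Oc2ccc(Br)cc2Br)c1
F4 | step 9 | 5-bromo-2-(2,4-dibromophenoxy)-4-methoxyphenyl methanesulfonate | COc1cc(Oc2ccc(Br)cc2Br)c(OS(C)(=O)=O)cc1Br
F5 | step 9 | 3,5-dibromo-2-(2,4-dibromophenoxy)-4-methoxyphenyl methanesulfonate | COc1c(Br)cc(OS(C)(=O)=O)c(Oc2ccc(Br)cc2Br)c1Br
A1 | alternative 1 | 2,6,8-tribromo-7-methoxy-11H-dibenzo[b,e][1,4]dioxepin-11-one | COc1c(Br)cc2OC(=O)c3cc(Br)ccc3Oc2c1Br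
A2 | alternative 1 | 2,4,7-tribromo-3-methoxy-9H-xanthen-9-one | COc1c(Br)cc2c(c1Br)Oc1ccc(Br)cc1C2=O
A3 | alternative 1 | 5-bromo-2-(2,4-dibromo-6-hydroxy-3-methoxyphenoxy)benzoic acid | COc1c(Br)cc(O)c(Oc2ccc(Br)cc2C(=O)O)c1Br
A4 | alternative 2 | methyl 3-(2,4-dibromophenoxy)-2-hydroxy-5-methoxybenzoate | COC(=O)c1cc(OC)cc(Oc2ccc(Br)cc2Br)c1O
A5 | alternative 2 | methyl 4-(2,4-dibromophenoxy)-3-oxobutanoate | COC(=O)CC(=O)COc1ccc(Br)cc1Br
A6 | alternative 2 | 4-(2,4-dibromophenoxy)-1-methoxy-1,3-bis(trimethylsilyloxy)buta-1,3-diene (double-bond geometry not defined) | COC(O[Si](C)(C)C)=CC(O[Si](C)(C)C)=COc1ccc(Br)cc1Br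
A7 | alternative 2 | 1,1,2,3,3-pentamethoxypropane | COC(OC)C(OC)C(OC)OC
A8 | alternative 2 | 2,4-dibromophenol | Oc1ccc(Br)cc1Br
A9 | alternative 3 | 2-[3,5-dibromo-2-(2,4-dibromophenoxy)-4-methoxyphenyl]-4,4,5,5-tetramethyl-1,3,2-dioxaborolane | COc1c(Br)cc(B2OC(C)(C)C(C)(C)O2)c(Oc2ccc(Br)cc2Br)c1Br
A10 | alternative 3 | 3,5-dibromo-4-methoxy-2H-pyran-2-one | COc1c(Br)coc(=O)c1Br
A11 | alternative 3 | 2-[(2,4-dibromophenoxy)ethynyl]-4,4,5,5-tetramethyl-1,3,2-dioxaborolane | CC1(C)OB(C#COc2ccc(Br)cc2Br)OC1(C)C
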